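**Retrosynthetic overview**

- Numbering: ring A is C1 (OMe), C2 (OH), C3 (H), C4 (carries hydroxymethyl C8), C5 (carries methylene C7), C6 (OH); ring B is the 2,3-dibromo-4,5-dihydroxyphenyl ring on C7.
- Feature: the adjacent carbon substituents C8 on C4 and C7 on C5 sit next to the C6 oxygen. This is the pattern left when a 3-alkoxybenzyne C4≡C5 takes a carbon nucleophile at C4 and a carbon electrophile at C5.
- Disconnections: C7–H and C8–H bonds (reductions) back to a 3-arylphthalide, then to a cyclic N-tert-butyl imidate, which is opened at C4–C8, C5–C7 and O–C8 into benzyne, tert-butyl isocyanide and the ring B aldehyde.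
- Ring order: rings A and B are bought as arenes; the only ring built is the five-membered imidate ring (step 10), carried as the lactone and opened again in step 12.
- Fragments: silyl triflate 10 from methyl 3,5-dihydroxy-4-methoxybenzoate (6 steps); aldehyde 14 from 5-bromovanillin (3 steps).

Key step: step 10

Remark: the target is achiral, so the C7 centre made in step 10 is left racemic and is erased in step 13; 5-bromovanillin is taken as a purchased starting material.

**Route**

Step 1
Reactants: 1 methyl 3,5-dihydroxy-4-methoxybenzoate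
Product: 2 methyl 3,5-bis(benzyloxy)-4-methoxybenzoate
Conditions: BnBr, K2CO3, DMF, 60 °C
Reagents that add atoms: benzyl bromide, BrCc1ccccc1
Why: Williamson ether synthesis; both phenols flanking the methoxy group are alkylated and the ester is untouched.

Step 2
Reactants: 2 methyl 3,5-bis(benzyloxy)-4-methoxybenzoate
Product: 3 [3,5-bis(benzyloxy)-4-methoxyphenyl]methanol
Conditions: LiAlH4, THF, 0 °C
Reagents that add atoms: none
Why: hydride reduction of an aryl ester to the benzylic alcohol; benzyl ethers are inert.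

Step 3
Reactants: 3 [3,5-bis(benzyloxy)-4-methoxyphenyl]methanol
Product: 4 3,5-bis(benzyloxy)-4-methoxybenzaldehyde
Conditions: MnO2, CH2Cl2, rt
Reagents that add atoms: none
Why: MnO2 oxidation of a benzylic alcohol stops cleanly at the aldehyde.

Step 4
Reactants: 4 3,5-bis(benzyloxy)-4-methoxybenzaldehyde
Product: 6 3,5-bis(benzyloxy)-4-methoxyphenol, via aryl formate 5 (not isolated)
Conditions: mCPBA, CH2Cl2, 0 °C to rt; then K2CO3 (cat.), MeOH, rt
Reagents that add atoms: mCPBA, OOC(=O)c1cccc(Cl)c1
Why: Baeyer–Villiger (Dakin-type) oxidation; the electron-rich trialkoxyaryl group migrates in the Criegee intermediate to give the formate, which is transesterified to the phenol in the same flask.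

Step 5
Reactants: 6 3,5-bis(benzyloxy)-4-methoxyphenol
Product: 7 3,5-bis(benzyloxy)-2-bromo-4-methoxyphenol
Conditions: NBS (1.0 equiv), CH2Cl2, −78 to 0 °C
Reagents that add atoms: N-bromosuccinimide, O=C1CCC(=O)N1Br
Why: electrophilic aromatic bromination; the para position is blocked by OMe and the two ortho positions are equivalent by symmetry, so one equivalent at low temperature should give a single monobromide.

Step 6
Reactants: 7 3,5-bis(benzyloxy)-2-bromo-4-methoxyphenol
Product: 10 3,5-bis(benzyloxy)-4-methoxy-2-(trimethylsilyl)phenyl trifluoromethanesulfonate, via aryl trimethylsilyl ether 8 (not isolated), via lithium 2-silylphenoxide 9 (not isolated)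
Conditions: HMDS, THF, 70 °C, evaporate; n-BuLi, THF, −78 °C; Tf2O, −78 °C to rt
Reagents that add atoms: hexamethyldisilazane, C[Si](C)(C)N[Si](C)(C)C; trifluoromethanesulfonic anhydride, O=S(=O)(OS(=O)(=O)C(F)(F)F)C(F)(F)F
Why: O-silylation, then bromine–lithium exchange triggers the anionic 1,3 O-to-C silyl shift (retro-Brook rearrangement) and the resulting phenoxide is triflated, the standard route to ortho-silylaryl triflates; exchange at −78 °C should outrun benzylic deprotonation of the benzyl ethers.

Step 7
Reactants: 11 5-bromovanillin (3-bromo-4-hydroxy-5-methoxybenzaldehyde)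
Product: 12 2,3-dibromo-4-hydroxy-5-methoxybenzaldehyde
Conditions: Br2, Fe powder (cat.), AcOH, rt to 50 °C
Reagents that add atoms: bromine, BrBr
Why: electrophilic aromatic bromination; the free position para to the methoxy group is the most activated, while the position between CHO and OMe is hindered.

Step 8
Reactants: 12 2,3-dibromo-4-hydroxy-5-methoxybenzaldehyde
Product: 13 2,3-dibromo-4,5-dihydroxybenzaldehyde
Conditions: BBr3, CH2Cl2, −78 °C to rt; H2O
Reagents that add atoms: none
Why: Lewis acid cleavage of the aryl methyl ether, assisted by the neighbouring phenol; the aldehyde and aryl bromides are tolerated.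

Step 9
Reactants: 13 2,3-dibromo-4,5-dihydroxybenzaldehyde
Product: 14 4,5-bis(benzyloxy)-2,3-dibromobenzaldehyde
Conditions: BnBr, K2CO3, DMF, 60 °C
Reagents that add atoms: benzyl bromide, BrCc1ccccc1
Why: Williamson ether synthesis on both catechol hydroxyls; the aldehyde has no enolisable position.

Step 10
Reactants: 10 3,5-bis(benzyloxy)-4-methoxy-2-(trimethylsilyl)phenyl trifluoromethanesulfonate; 14 4,5-bis(benzyloxy)-2,3-dibromobenzaldehyde; 15 tert-butyl isocyanide
Product: 17 racemic (Z)-4,6-bis(benzyloxy)-3-[4,5-bis(benzyloxy)-2,3-dibromophenyl]-N-tert-butyl-5-methoxy-2-benzofuran-1(3H)-imine, via benzyne 16 (not isolated)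
Conditions: KF, 18-crown-6, THF, 0 °C to rt (10 and 15 in slight excess over 14)
Reagents that add atoms: none
Why: Fluoride attacks silicon of 10 and triflate leaves to give benzyne 16 (triple bond C4–C5); the isocyanide carbon adds at C4 (bond C4–C8) to give a C5 aryl anion/nitrilium zwitterion, the anion adds to the carbonyl of 14 (bond C5–C7), and the alkoxide attacks the nitrilium carbon C8. This is the known three-component coupling of arynes, isocyanides and aldehydes to N-substituted iminoisobenzofurans, which proceeds with the same sense of addition on 3-methoxybenzyne. The one new ring, the five-membered O–C7–C5–C4–C8 imidate ring, closes in a 5-exo-dig mode, and anti addition across the nitrilium should place tert-butyl syn to the ring oxygen (Z). The new stereocentre C7 forms without a controlling element and is racemic, which is harmless because it becomes CH2 in step 13. The selectivity needed is regiochemical: the inductively withdrawing C6 benzyloxy group distorts the aryne so that C4 is the more electrophilic and less hindered terminus and the negative charge develops at C5 in the ring plane beside the C6–O bond, and the weak opposing effect of the more remote C2 benzyloxy group should not override this. No organometallic reagent or palladium catalyst is present, so the two aryl bromides of 14 are not at risk.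

Step 11
Reactants: 17 racemic (Z)-4,6-bis(benzyloxy)-3-[4,5-bis(benzyloxy)-2,3-dibromophenyl]-N-tert-butyl-5-methoxy-2-benzofuran-1(3H)-imine
Product: 18 racemic 4,6-bis(benzyloxy)-3-[4,5-bis(benzyloxy)-2,3-dibromophenyl]-5-methoxy-2-benzofuran-1(3H)-one
Conditions: 1 M aq. HCl, THF, 40 °C
Reagents that add atoms: water, O
Why: acid hydrolysis of a cyclic imidate; N-protonation, addition of water at C8 and loss of tert-butylammonium from the tetrahedral intermediate should give the lactone, with benzyl ethers and aryl bromides unaffected.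

Step 12
Reactants: 18 racemic 4,6-bis(benzyloxy)-3-[4,5-bis(benzyloxy)-2,3-dibromophenyl]-5-methoxy-2-benzofuran-1(3H)-one
Product: 19 racemic [4,5-bis(benzyloxy)-2,3-dibromophenyl][2,4-bis(benzyloxy)-6-(hydroxymethyl)-3-methoxyphenyl]methanol
Conditions: LiBH4, THF, 0 °C to 40 °C
Reagents that add atoms: none
Why: hydride reduction of the lactone to the diol; LiBH4 leaves aryl bromides and benzyl ethers alone.

Step 13
Reactants: 19 racemic [4,5-bis(benzyloxy)-2,3-dibromophenyl][2,4-bis(benzyloxy)-6-(hydroxymethyl)-3-methoxyphenyl]methanol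
Product: 20 {3,5-bis(benzyloxy)-2-[(4,5-bis(benzyloxy)-2,3-dibromophenyl)methyl]-4-methoxyphenyl}methanol
Conditions: Et3SiH, TFA, CH2Cl2, −20 to 0 °C; aq. NaHCO3/MeOH work-up
Reagents that add atoms: none
Why: ionic hydrogenation; the doubly benzylic C7 carbinol, ortho and para to benzyloxy groups, ionises far more readily than the primary C8 carbinol and the cation is reduced by the silane, any cyclic ether formed by capture of the cation by the C8 hydroxyl re-ionises at C7 and is funnelled to the same product, and the only stereocentre is removed.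

Step 14
Reactants: 20 {3,5-bis(benzyloxy)-2-[(4,5-bis(benzyloxy)-2,3-dibromophenyl)methyl]-4-methoxyphenyl}methanol
Product: 21 4-[(2,3-dibromo-4,5-dihydroxyphenyl)methyl]-5-(hydroxymethyl)-2-methoxybenzene-1,3-diol (target)
Conditions: BCl3, C6Me5H, CH2Cl2, −78 °C; aq. pH 7 phosphate buffer at −78 °C
Reagents that add atoms: none
Why: BCl3 debenzylation with pentamethylbenzene as a non-Lewis-basic cation scavenger should cleave the four aryl benzyl ethers at −78 °C without touching the aryl bromides or the methyl ether, the scavenger preventing C-benzylation of the electron-rich rings and the C8 hydroxyl being held as its dichloroborinate until the aqueous quench.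

**Compound list**

1 | methyl 3,5-dihydroxy-4-methoxybenzoate | COC(=O)c1cc(O)c(OC)c(O)c1 | starting material
2 | methyl 3,5-bis(benzyloxy)-4-methoxybenzoate | COC(=O)c1cc(OCc2ccccc2)c(OC)c(OCc2ccccc2)c1 | intermediate
3 | [3,5-bis(benzyloxy)-4-methoxyphenyl]methanol | OCc1cc(OCc2ccccc2)c(OC)c(OCc2ccccc2)c1 | intermediate
4 | 3,5-bis(benzyloxy)-4-methoxybenzaldehyde | O=Cc1cc(OCc2ccccc2)c(OC)c(OCc2ccccc2)c1 | intermediate
5 | 3,5-bis(benzyloxy)-4-methoxyphenyl formate | O=COc1cc(OCc2ccccc2)c(OC)c(OCc2ccccc2)c1 | intermediate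
6 | 3,5-bis(benzyloxy)-4-methoxyphenol | Oc1cc(OCc2ccccc2)c(OC)c(OCc2ccccc2)c1 | intermediate
7 | 3,5-bis(benzyloxy)-2-bromo-4-methoxyphenol | Oc1cc(OCc2ccccc2)c(OC)c(OCc2ccccc2)c1Br | intermediate
8 | [3,5-bis(benzyloxy)-2-bromo-4-methoxyphenoxy]trimethylsilane | C[Si](C)(C)Oc1cc(OCc2ccccc2)c(OC)c(OCc2ccccc2)c1Br | intermediate
9 | lithium 3,5-bis(benzyloxy)-4-methoxy-2-(trimethylsilyl)phenoxide | [Li+].[O-]c1cc(OCc2ccccc2)c(OC)c(OCc2ccccc2)c1[Si](C)(C)C | intermediate
10 | 3,5-bis(benzyloxy)-4-methoxy-2-(trimethylsilyl)phenyl trifluoromethanesulfonate | COc1c(OCc2ccccc2)cc(OS(=O)(=O)C(F)(F)F)c([Si](C)(C)C)c1OCc1ccccc1 | intermediate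
11 | 5-bromovanillin (3-bromo-4-hydroxy-5-methoxybenzaldehyde) | COc1cc(C=O)cc(Br)c1O | starting material
12 | 2,3-dibromo-4-hydroxy-5-methoxybenzaldehyde | COc1cc(C=O)c(Br)c(Br)c1O | intermediate
13 | 2,3-dibromo-4,5-dihydroxybenzaldehyde | O=Cc1cc(O)c(O)c(Br)c1Br | intermediate
14 | 4,5-bis(benzyloxy)-2,3-dibromobenzaldehyde | O=Cc1cc(OCc2ccccc2)c(OCc2ccccc2)c(Br)c1Br | intermediate
15 | tert-butyl isocyanide | [C-]#[N+]C(C)(C)C | starting material
16 | 3,5-bis(benzyloxy)-4-methoxybenzyne (1,2-didehydro arene, triple bond C4–C5 of ring A) | COC1=C(OCc2ccccc2)C#CC=C1OCc1ccccc1 | intermediate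
17 | racemic (Z)-4,6-bis(benzyloxy)-3-[4,5-bis(benzyloxy)-2,3-dibromophenyl]-N-tert-butyl-5-methoxy-2-benzofuran-1(3H)-imine | CC(C)(C)/N=C1\OC(c2cc(OCc3ccccc3)c(OCc3ccccc3)c(Br)c2Br)c2c(OCc3ccccc3)c(OC)c(OCc3ccccc3)cc12 | intermediate
18 | racemic 4,6-bis(benzyloxy)-3-[4,5-bis(benzyloxy)-2,3-dibromophenyl]-5-methoxy-2-benzofuran-1(3H)-one | O=C1OC(c2cc(OCc3ccccc3)c(OCc3ccccc3)c(Br)c2Br)c2c(OCc3ccccc3)c(OC)c(OCc3ccccc3)cc12 | intermediate
19 | racemic [4,5-bis(benzyloxy)-2,3-dibromophenyl][2,4-bis(benzyloxy)-6-(hydroxymethyl)-3-methoxyphenyl]methanol | OCc1cc(OCc2ccccc2)c(OC)c(OCc2ccccc2)c1C(O)c1cc(OCc2ccccc2)c(OCc2ccccc2)c(Br)c1Br | intermediate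
20 | {3,5-bis(benzyloxy)-2-[(4,5-bis(benzyloxy)-2,3-dibromophenyl)methyl]-4-methoxyphenyl}methanol | OCc1cc(OCc2ccccc2)c(OC)c(OCc2ccccc2)c1Cc1cc(OCc2ccccc2)c(OCc2ccccc2)c(Br)c1Br | intermediate
21 | 4-[(2,3-dibromo-4,5-dihydroxyphenyl)methyl]-5-(hydroxymethyl)-2-methoxybenzene-1,3-diol | COc1c(O)cc(CO)c(Cc2cc(O)c(O)c(Br)c2Br)c1O | target

**Step count**

Total: 14 steps. Longest linear sequence: 11 steps (steps 1–6 and 10–14, from compound 1).

**Steps most likely to fail**

Step 10. The hindered, rather electron-rich ortho-bromo aldehyde may intercept the aryl anion/nitrilium zwitterion too slowly. The zwitterion would then be lost to protonation, to a second aryne or to isocyanide oligomerisation, and the regiochemistry could erode if the C6 benzyloxy control is weaker than expected. Fallback: build the phthalide by directed ortho-metalation instead. Ester 2 is treated with Me2AlNEt2 (from AlMe3 and Et2NH, toluene, 80 °C) to give N,N-diethyl-3,5-bis(benzyloxy)-4-methoxybenzamide F1. Lithiation with s-BuLi/TMEDA (THF, −78 °C) occurs between the amide and a benzyloxy group (both such positions are equivalent). Transmetalation with MgBr2·OEt2 and addition to aldehyde 14 should give racemic 3,5-bis(benzyloxy)-2-{[4,5-bis(benzyloxy)-2,3-dibromophenyl](hydroxy)methyl}-N,N-diethyl-4-methoxybenzamide F2. Lactonisation with TsOH in toluene at 80 °C then returns to the route at phthalide 18.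

Step 14. BCl3 may ionise the C8–O bond of the free hydroxymethyl group, leading to chloride formation or Friedel–Crafts capture by pentamethylbenzene; less likely, the C1 methyl ether flanked by two oxygens could be lost. Fallback: debenzylate before C8 is reduced, so that the hydroxymethyl group is formed last under non-acidic conditions. Phthalide 18 is treated with BCl3/C6Me5H (CH2Cl2, −78 °C) to give racemic 3-(2,3-dibromo-4,5-dihydroxyphenyl)-4,6-dihydroxy-5-methoxy-2-benzofuran-1(3H)-one F3. Ionic hydrogenation (Et3SiH, TFA, 50 °C), eased by the now free ortho and para hydroxyl groups, opens the lactone at C7 to 2-[(2,3-dibromo-4,5-dihydroxyphenyl)methyl]-3,5-dihydroxy-4-methoxybenzoic acid F4. Excess BH3·THF (0 °C to rt, aqueous work-up to hydrolyse aryl borates) reduces the acid and returns to the route at target 21.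

Step 13. Ionisation and reduction may compete at the primary C8 carbinol (para to the methoxy group), the reaction may stall at the cyclic ether formed when the C8 hydroxyl captures the C7 cation, or the cation may alkylate an arene. Fallback: block the C8 hydroxyl first. From diol 19, AcCl/2,4,6-collidine (CH2Cl2, −78 °C) should acetylate only the primary hydroxyl to give racemic {3,5-bis(benzyloxy)-2-[(4,5-bis(benzyloxy)-2,3-dibromophenyl)(hydroxy)methyl]-4-methoxyphenyl}methyl acetate F5. Et3SiH/TFA (CH2Cl2, 0 °C) then deoxygenates C7 to {3,5-bis(benzyloxy)-2-[(4,5-bis(benzyloxy)-2,3-dibromophenyl)methyl]-4-methoxyphenyl}methyl acetate F6; the ester cannot close the cyclic ether and disfavours ionisation at C8. K2CO3/MeOH removes the acetate and returns to the route at alcohol 20.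

**Further compounds**

F1 | step 10 | N,N-diethyl-3,5-bis(benzyloxy)-4-methoxybenzamide | CCN(CC)C(=O)c1cc(OCc2ccccc2)c(OC)c(OCc2ccccc2)c1
F2 | step 10 | racemic 3,5-bis(benzyloxy)-2-{[4,5-bis(benzyloxy)-2,3-dibromophenyl](hydroxy)methyl}-N,N-diethyl-4-methoxybenzamide | CCN(CC)C(=O)c1cc(OCc2ccccc2)c(OC)c(OCc2ccccc2)c1C(O)c1cc(OCc2ccccc2)c(OCc2ccccc2)c(Br)c1Br
F3 | step 14 | racemic 3-(2,3-dibromo-4,5-dihydroxyphenyl)-4,6-dihydroxy-5-methoxy-2-benzofuran-1(3H)-one | O=C1OC(c2cc(O)c(O)c(Br)c2Br)c2c(O)c(OC)c(O)cc12
F4 | step 14 | 2-[(2,3-dibromo-4,5-dihydroxyphenyl)methyl]-3,5-dihydroxy-4-methoxybenzoic acid | OC(=O)c1cc(O)c(OC)c(O)c1Cc1cc(O)c(O)c(Br)c1Br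
F5 | step 13 | racemic {3,5-bis(benzyloxy)-2-[(4,5-bis(benzyloxy)-2,3-dibromophenyl)(hydroxy)methyl]-4-methoxyphenyl}methyl acetate | CC(=O)OCc1cc(OCc2ccccc2)c(OC)c(OCc2ccccc2)c1C(O)c1cc(OCc2ccccc2)c(OCc2ccccc2)c(Br)c1Br
F6 | step 13 | {3,5-bis(benzyloxy)-2-[(4,5-bis(benzyloxy)-2,3-dibromophenyl)methyl]-4-methoxyphenyl}methyl acetate | CC(=O)OCc1cc(OCc2ccccc2)c(OC)c(OCc2ccccc2)c1Cc1cc(OCc2ccccc2)c(OCc2ccccc2)c(Br)c1Br
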